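**Retrosynthetic overview**

1. Numbering used below (drimane-type): ring A = C1(OH)–C2–C3(Cl)–C4(CH3, side chain)–C5–C10(CH3); ring B = C5–C6–C7=C8(CO2Me)–C9(CHO)–C10; α is the face of H-5, β the face of the C10 methyl.
2. Last disconnections: the (R)-isopropenyl carbinol (asymmetric Nozaki–Hiyama–Kishi addition to a side-chain aldehyde) and the C9 aldehyde (carried as its dimethyl acetal).
3. Key disconnection C9–C10, closing ring B (second ring): hydrogen-atom transfer to an exocyclic methylidene on ring A gives the C10 radical, which adds 6-endo to C9 of a (Z)-acrylate and expels acetate from C7.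
4. Enabling feature: the quaternary ring-fusion carbon C10 carries a methyl group (a latent C10=CH2 of ring A, whose allylic oxidation also delivers the axial C1 hydroxyl), and C9 is the allylic carbon next to the C7=C8 enoate of ring B, so C9–C10 is the bond of a radical allylic substitution.
5. Ring A (first ring) is cut at C4–C5: chloronium-type cation–allylsilane cyclisation of an acyclic (Z)-allylsilane whose C3 chloride comes from an organocatalytic aldehyde α-chlorination.

Key step: step 15

Remark on the chemistry: the carbinol carbon made in step 6 and the acetoxy-bearing carbon C7 made in step 13 are destroyed later, so both epimers are carried; the senses of induction of the chiral amine (step 5) and the chiral chromium ligand (step 18) are assigned by analogy, and the antipodal reagent would be taken if needed.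

**Route**

Step 1
Reactants: 1 2,3-dihydrofuran; 2 4-bromo-1,1-dimethoxybutane
Product: 4 5-(4,4-dimethoxybutyl)-2,3-dihydrofuran, via 5-lithio-2,3-dihydrofuran 3 (not isolated)
Conditions: t-BuLi, THF, −78 → 0 °C; then 2, −30 °C → rt
Reagents that add atoms: none
Why: α-Lithiation of the enol ether (vinylic C–H next to oxygen) followed by SN2 alkylation with the primary bromide should give the 5-substituted dihydrofuran; no stereocentre is formed.

Step 2
Reactants: 4 5-(4,4-dimethoxybutyl)-2,3-dihydrofuran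
Product: 5 (3Z)-8,8-dimethoxy-4-[(trimethylsilyl)methyl]oct-3-en-1-ol
Conditions: Me3SiCH2MgCl (3 equiv), NiCl2(PPh3)2 (5 mol %), toluene, 90 °C
Reagents that add atoms: (trimethylsilyl)methylmagnesium chloride, C[Si](C)(C)C[Mg]Cl
Why: Kumada-type nickel-catalysed cross-coupling at the enol ether C–O bond (oxidative addition of zerovalent nickel, transmetalation, reductive elimination) opens the ring with retention of alkene geometry, so CH2SiMe3 takes the place of oxygen cis to the hydroxyethyl arm and the (Z)-allylsilane should result.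

Step 3
Reactants: 5 (3Z)-8,8-dimethoxy-4-[(trimethylsilyl)methyl]oct-3-en-1-ol
Product: 6 tert-butyl{[(3Z)-8,8-dimethoxy-4-[(trimethylsilyl)methyl]oct-3-en-1-yl]oxy}dimethylsilane
Conditions: TBSCl, imidazole, DMF, rt
Reagents that add atoms: tert-butyldimethylsilyl chloride, CC(C)(C)[Si](C)(C)Cl
Why: Standard silylation of the primary alcohol, which protects the C7 oxygen through the organometallic and oxidation steps.

Step 4
Reactants: 6 tert-butyl{[(3Z)-8,8-dimethoxy-4-[(trimethylsilyl)methyl]oct-3-en-1-yl]oxy}dimethylsilane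
Product: 7 (5Z)-8-[(tert-butyldimethylsilyl)oxy]-5-[(trimethylsilyl)methyl]oct-5-enal
Conditions: PPTS (cat.), acetone/H2O (10:1), 40 °C
Reagents that add atoms: water, O
Why: Mild acid-catalysed acetal hydrolysis should free the aldehyde while the primary silyl ether and the allylsilane survive.

Step 5
Reactants: 7 (5Z)-8-[(tert-butyldimethylsilyl)oxy]-5-[(trimethylsilyl)methyl]oct-5-enal
Product: 8 (2S,5Z)-8-[(tert-butyldimethylsilyl)oxy]-2-chloro-5-[(trimethylsilyl)methyl]oct-5-enal
Conditions: NCS, (2R,5R)-2,5-diphenylpyrrolidine (10 mol %), CH2Cl2, −20 °C → rt; crude product used at once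
Reagents that add atoms: N-chlorosuccinimide, O=C1CCC(=O)N1Cl
Why: Enamine-catalysed enantioselective α-chlorination of the aldehyde, in which the C2-symmetric amine shields one face of the enamine so that chlorine should enter to give the (2S) centre (the future C3).

Step 6
Reactants: 8 (2S,5Z)-8-[(tert-butyldimethylsilyl)oxy]-2-chloro-5-[(trimethylsilyl)methyl]oct-5-enal
Product: 9 (3S,6Z)-9-[(tert-butyldimethylsilyl)oxy]-3-chloro-6-[(trimethylsilyl)methyl]non-6-en-2-ol (both C2 epimers)
Conditions: MeMgBr, THF, −78 °C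
Reagents that add atoms: methylmagnesium bromide, C[Mg]Br
Why: Grignard 1,2-addition to the aldehyde at low temperature should outrun enolisation of the α-chloro aldehyde; the new carbinol centre is not controlled because step 7 removes it.

Step 7
Reactants: 9 (3S,6Z)-9-[(tert-butyldimethylsilyl)oxy]-3-chloro-6-[(trimethylsilyl)methyl]non-6-en-2-ol
Product: 10 (3S,6Z)-9-[(tert-butyldimethylsilyl)oxy]-3-chloro-6-[(trimethylsilyl)methyl]non-6-en-2-one
Conditions: Dess–Martin periodinane, CH2Cl2, 0 °C → rt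
Reagents that add atoms: none
Why: Dess–Martin oxidation under non-basic conditions should give the α-chloro methyl ketone without epimerisation of the chlorine-bearing centre.

Step 8
Reactants: 10 (3S,6Z)-9-[(tert-butyldimethylsilyl)oxy]-3-chloro-6-[(trimethylsilyl)methyl]non-6-en-2-one; 11 (3-bromopropoxy)(tert-butyl)diphenylsilane
Product: 14 (4R,5S,8Z)-11-[(tert-butyldimethylsilyl)oxy]-1-[(tert-butyldiphenylsilyl)oxy]-5-chloro-4-methyl-8-[(trimethylsilyl)methyl]undec-8-en-4-yl trifluoroacetate, via Grignard reagent 12 (not isolated), via bromomagnesium alkoxide 13 (not isolated)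
Conditions: 11, Mg, THF, rt; then 10, THF, −78 °C; then (CF3CO)2O, −78 → 0 °C; product used crude
Reagents that add atoms: trifluoroacetic anhydride, O=C(OC(=O)C(F)(F)F)C(F)(F)F
Why: Grignard addition to the α-chloro ketone under Cornforth (polar Felkin–Anh) control, with C–Cl anti to C=O and attack past the small hydrogen, should set the tertiary centre C4 as (4R) with chlorine and oxygen able to stand anti-periplanar, and in situ O-acylation of the alkoxide installs the leaving group.

Step 9
Reactants: 14 (4R,5S,8Z)-11-[(tert-butyldimethylsilyl)oxy]-1-[(tert-butyldiphenylsilyl)oxy]-5-chloro-4-methyl-8-[(trimethylsilyl)methyl]undec-8-en-4-yl trifluoroacetate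
Product: 15 tert-butyl{2-[(1R,2S,3S)-2-{3-[(tert-butyldiphenylsilyl)oxy]propyl}-3-chloro-2-methyl-6-methylidenecyclohexyl]ethoxy}dimethylsilane
Conditions: Me2AlCl (2.2 equiv), CH2Cl2, −78 → −40 °C
Reagents that add atoms: none
Why: Proposed new method: Me2AlCl should ionise the tertiary trifluoroacetate with anchimeric help from the anti-periplanar C3 chlorine (chloronium-like ion, inversion at C4), the allylsilane γ-carbon C5 then opens it at C4 from the opposite face (second inversion, so C5 takes the place of the ester oxygen) through a chair with equatorial chlorine, and loss of Me3Si from the β-silyl cation leaves the exocyclic methylidene, whereby C3 is carried over, C4 follows from the double inversion and C5 from the (Z)-allylsilane geometry (tether equatorial, H-5 anti to the axial C4 methyl); the closest known reaction types are chloronium-induced polyene cyclisations with chlorosulfonium reagents, enantiospecific bromonium-initiated polyene cyclisations started by ionising bromohydrin esters, and Lewis-acid epoxide–allylsilane cyclisations.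

Step 10
Reactants: 15 tert-butyl{2-[(1R,2S,3S)-2-{3-[(tert-butyldiphenylsilyl)oxy]propyl}-3-chloro-2-methyl-6-methylidenecyclohexyl]ethoxy}dimethylsilane
Product: 16 2-[(1R,2S,3S)-2-{3-[(tert-butyldiphenylsilyl)oxy]propyl}-3-chloro-2-methyl-6-methylidenecyclohexyl]ethan-1-ol
Conditions: CSA (cat.), MeOH/CH2Cl2 (1:1), 0 °C
Reagents that add atoms: none
Why: Acid-catalysed methanolysis should remove the primary tert-butyldimethylsilyl ether much faster than the bulkier tert-butyldiphenylsilyl ether.

Step 11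
Reactants: 16 2-[(1R,2S,3S)-2-{3-[(tert-butyldiphenylsilyl)oxy]propyl}-3-chloro-2-methyl-6-methylidenecyclohexyl]ethan-1-ol
Product: 17 2-[(1R,2S,3S)-2-{3-[(tert-butyldiphenylsilyl)oxy]propyl}-3-chloro-2-methyl-6-methylidenecyclohexyl]acetaldehyde
Conditions: Dess–Martin periodinane, CH2Cl2, rt
Reagents that add atoms: none
Why: Dess–Martin oxidation of the primary alcohol to the aldehyde; no α-stereocentre is at risk.

Step 12
Reactants: 18 3,3-dimethoxyprop-1-yne
Product: 20 methyl 4,4-dimethoxybut-2-ynoate, via lithium acetylide 19 (not isolated)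
Conditions: n-BuLi, THF, −78 °C; then ClCO2Me, −78 → 0 °C
Reagents that add atoms: methyl chloroformate, COC(=O)Cl
Why: Deprotonation of the terminal alkyne and C-acylation of the lithium acetylide with the chloroformate.

Step 13
Reactants: 17 2-[(1R,2S,3S)-2-{3-[(tert-butyldiphenylsilyl)oxy]propyl}-3-chloro-2-methyl-6-methylidenecyclohexyl]acetaldehyde; 20 methyl 4,4-dimethoxybut-2-ynoate
Product: 23 methyl (2Z)-2-{1-acetoxy-2-[(1R,2S,3S)-2-{3-[(tert-butyldiphenylsilyl)oxy]propyl}-3-chloro-2-methyl-6-methylidenecyclohexyl]ethyl}-4,4-dimethoxybut-2-enoate (both epimers at the acetoxy carbon), via vinylalane 21 (not isolated), via aluminium alkoxide 22 (not isolated)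
Conditions: i-Bu2AlH, NMO, THF, 0 °C, then 20; then 17, 0 °C → rt; then Ac2O, DMAP (cat.), rt
Reagents that add atoms: acetic anhydride, CC(=O)OC(C)=O
Why: syn-Hydroalumination of the ynoate (hydride to the β-carbon, aluminium α to the ester) gives the α-alumino acrylate, which adds to the aldehyde (Morita–Baylis–Hillman-type vinylalumination) with retention at the alkenyl–aluminium bond so that the acetal carbon is cis to the ester ((Z) geometry), and acetic anhydride caps the alkoxide; the acetoxy-bearing centre is lost in step 15.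

Step 14
Reactants: 23 methyl (2Z)-2-{1-acetoxy-2-[(1R,2S,3S)-2-{3-[(tert-butyldiphenylsilyl)oxy]propyl}-3-chloro-2-methyl-6-methylidenecyclohexyl]ethyl}-4,4-dimethoxybut-2-enoate
Product: 24 methyl (2Z)-2-{1-acetoxy-2-[(1R,2S,3S,5S)-2-{3-[(tert-butyldiphenylsilyl)oxy]propyl}-3-chloro-5-hydroxy-2-methyl-6-methylidenecyclohexyl]ethyl}-4,4-dimethoxybut-2-enoate
Conditions: SeO2 (0.3 equiv), t-BuOOH, CH2Cl2, rt
Reagents that add atoms: tert-butyl hydroperoxide, CC(C)(C)OO (terminal oxidant; the oxygen is passed on by catalytic selenium dioxide, O=[Se]=O)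
Why: Riley-type allylic oxidation (ene reaction at the CH2 terminus of the methylidene, then [2,3]-sigmatropic shift) should prefer the ring CH2 (C1) over the hindered CH (C5) and replace the axial allylic hydrogen, giving the axial 1α-alcohol as in the oxidation of 8(17)-labdenes to 7α-alcohols.

Step 15
Reactants: 24 methyl (2Z)-2-{1-acetoxy-2-[(1R,2S,3S,5S)-2-{3-[(tert-butyldiphenylsilyl)oxy]propyl}-3-chloro-5-hydroxy-2-methyl-6-methylidenecyclohexyl]ethyl}-4,4-dimethoxybut-2-enoate
Product: 25 methyl (1S,3S,4S,5R,9R,10S)-4-{3-[(tert-butyldiphenylsilyl)oxy]propyl}-3-chloro-9-(dimethoxymethyl)-1-hydroxy-4,10-dimethyl-1,2,3,4,5,6,9,10-octahydronaphthalene-8-carboxylate (overview numbering; trans-fused, 1α-OH, 3β-Cl, 4β-CH3, 9β-CH(OMe)2, 10β-CH3)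
Conditions: Fe(acac)3 (30 mol %), PhSiH3 (2.5 equiv), EtOH, 60 °C, degassed
Reagents that add atoms: none
Why: Proposed new method: an iron hydride formed from Fe(acac)3 and PhSiH3 transfers a hydrogen atom to the CH2 terminus of the ring A methylidene, which creates the angular methyl and the tertiary C10 radical; this nucleophilic radical adds to C9, the β-carbon of the (Z)-acrylate, the α-ester radical is reduced by divalent iron to the ester enolate, and E1cB loss of acetate from C7 leaves the C7=C8 enoate. The closest known reaction types are the iron-catalysed reductive olefin coupling (Giese addition after hydrogen-atom transfer), radical allylation with 2-(acetoxymethyl)acrylates, and oxidative radical polyene cyclisations that close the second ring of trans-decalins from a tertiary C10 radical. Ring B closes in the 6-endo-trig mode. C10 is controlled by a chair-like transition state in which the C5 tether and the forming C9–C10 bond are equatorial on ring A and the new methyl is axial (trans ring fusion); C9 is controlled by the (Z) geometry of the acrylate, which keeps the CH(OMe)2 group anti to C7 and therefore pseudo-equatorial (H-9 anti to the angular methyl). The step needs hydrogen-atom transfer to the electron-rich 1,1-disubstituted alkene and not to the electron-poor acrylate, and bond formation at C9 and not at the fully substituted C8; the polarity match of the tertiary radical with the acrylate β-carbon and the absence of any other alkene should secure both.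

Step 16
Reactants: 25 methyl (1S,3S,4S,5R,9R,10S)-4-{3-[(tert-butyldiphenylsilyl)oxy]propyl}-3-chloro-9-(dimethoxymethyl)-1-hydroxy-4,10-dimethyl-octahydronaphthalene-8-carboxylate
Product: 26 methyl (1S,3S,4S,5R,9R,10S)-3-chloro-9-(dimethoxymethyl)-1-hydroxy-4-(3-hydroxypropyl)-4,10-dimethyl-octahydronaphthalene-8-carboxylate
Conditions: TBAF, THF, 0 °C → rt
Reagents that add atoms: none
Why: Fluoride cleaves the silicon–oxygen bond of the remaining silyl ether; the hindered secondary alcohol, the chloride, the ester and the acetal should not be affected.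

Step 17
Reactants: 26 methyl (1S,3S,4S,5R,9R,10S)-3-chloro-9-(dimethoxymethyl)-1-hydroxy-4-(3-hydroxypropyl)-4,10-dimethyl-octahydronaphthalene-8-carboxylate
Product: 27 methyl (1S,3S,4S,5R,9R,10S)-3-chloro-9-(dimethoxymethyl)-1-hydroxy-4,10-dimethyl-4-(3-oxopropyl)-octahydronaphthalene-8-carboxylate
Conditions: TEMPO (10 mol %), PhI(OAc)2, CH2Cl2, rt
Reagents that add atoms: none
Why: Nitroxyl-catalysed oxidation is selective for the primary alcohol over the hindered axial secondary alcohol and stops at the aldehyde.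

Step 18
Reactants: 27 methyl (1S,3S,4S,5R,9R,10S)-3-chloro-9-(dimethoxymethyl)-1-hydroxy-4,10-dimethyl-4-(3-oxopropyl)-octahydronaphthalene-8-carboxylate
Product: 28 methyl (1S,3S,4S,5R,9R,10S)-3-chloro-9-(dimethoxymethyl)-1-hydroxy-4-[(3R)-3-hydroxy-4-methylpent-4-en-1-yl]-4,10-dimethyl-octahydronaphthalene-8-carboxylate
Conditions: 2-bromopropene, CrCl2 (4 equiv), NiCl2 (cat.), chiral oxazoline–sulfonamide ligand, Et3N, THF, rt
Reagents that add atoms: 2-bromopropene, C=C(C)Br
Why: Asymmetric Nozaki–Hiyama–Kishi reaction, in which the isopropenylchromium species adds chemoselectively to the aldehyde and the chiral ligand on chromium (reagent control) should set the (R) carbinol.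

Step 19
Reactants: 28 methyl (1S,3S,4S,5R,9R,10S)-3-chloro-9-(dimethoxymethyl)-1-hydroxy-4-[(3R)-3-hydroxy-4-methylpent-4-en-1-yl]-4,10-dimethyl-octahydronaphthalene-8-carboxylate
Product: 29 CNP0159496.2, methyl (1S,3S,4S,5R,9R,10S)-3-chloro-9-formyl-1-hydroxy-4-[(3R)-3-hydroxy-4-methylpent-4-en-1-yl]-4,10-dimethyl-octahydronaphthalene-8-carboxylate
Conditions: PPTS, acetone/H2O (10:1), 40 °C
Reagents that add atoms: water, O
Why: Mild acid-catalysed hydrolysis of the dimethyl acetal, weak enough that the β,γ-unsaturated aldehyde should neither epimerise at C9 nor move into conjugation and the allylic alcohol should not ionise.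

**Compound list**

1 | 2,3-dihydrofuran | C1CC=CO1 | starting material
2 | 4-bromo-1,1-dimethoxybutane | COC(OC)CCCBr | starting material
3 | 5-lithio-2,3-dihydrofuran | [Li]C1=CCCO1 | intermediate
4 | 5-(4,4-dimethoxybutyl)-2,3-dihydrofuran | COC(OC)CCCC1=CCCO1 | intermediate
5 | (3Z)-8,8-dimethoxy-4-[(trimethylsilyl)methyl]oct-3-en-1-ol | OCC/C=C(\C[Si](C)(C)C)CCCC(OC)OC | intermediate
6 | tert-butyl{[(3Z)-8,8-dimethoxy-4-[(trimethylsilyl)methyl]oct-3-en-1-yl]oxy}dimethylsilane | CC(C)(C)[Si](C)(C)OCC/C=C(\C[Si](C)(C)C)CCCC(OC)OC | intermediate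
7 | (5Z)-8-[(tert-butyldimethylsilyl)oxy]-5-[(trimethylsilyl)methyl]oct-5-enal | CC(C)(C)[Si](C)(C)OCC/C=C(\C[Si](C)(C)C)CCCC=O | intermediate
8 | (2S,5Z)-8-[(tert-butyldimethylsilyl)oxy]-2-chloro-5-[(trimethylsilyl)methyl]oct-5-enal | O=C[C@@H](Cl)CC/C(C[Si](C)(C)C)=C/CCO[Si](C)(C)C(C)(C)C | intermediate
9 | (3S,6Z)-9-[(tert-butyldimethylsilyl)oxy]-3-chloro-6-[(trimethylsilyl)methyl]non-6-en-2-ol, both C2 epimers | CC(O)[C@@H](Cl)CC/C(C[Si](C)(C)C)=C/CCO[Si](C)(C)C(C)(C)C | intermediate
10 | (3S,6Z)-9-[(tert-butyldimethylsilyl)oxy]-3-chloro-6-[(trimethylsilyl)methyl]non-6-en-2-one | CC(=O)[C@@H](Cl)CC/C(C[Si](C)(C)C)=C/CCO[Si](C)(C)C(C)(C)C | intermediate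
11 | (3-bromopropoxy)(tert-butyl)diphenylsilane | BrCCCO[Si](c1ccccc1)(c1ccccc1)C(C)(C)C | starting material
12 | {3-[(tert-butyldiphenylsilyl)oxy]propyl}magnesium bromide | Br[Mg]CCCO[Si](c1ccccc1)(c1ccccc1)C(C)(C)C | intermediate
13 | bromomagnesium (4R,5S,8Z)-11-[(tert-butyldimethylsilyl)oxy]-1-[(tert-butyldiphenylsilyl)oxy]-5-chloro-4-methyl-8-[(trimethylsilyl)methyl]undec-8-en-4-olate | CC(C)(C)[Si](c1ccccc1)(c1ccccc1)OCCC[C@](O[Mg]Br)(C)[C@@H](Cl)CC/C(C[Si](C)(C)C)=C/CCO[Si](C)(C)C(C)(C)C | intermediate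
14 | (4R,5S,8Z)-11-[(tert-butyldimethylsilyl)oxy]-1-[(tert-butyldiphenylsilyl)oxy]-5-chloro-4-methyl-8-[(trimethylsilyl)methyl]undec-8-en-4-yl trifluoroacetate | CC(C)(C)[Si](c1ccccc1)(c1ccccc1)OCCC[C@](OC(=O)C(F)(F)F)(C)[C@@H](Cl)CC/C(C[Si](C)(C)C)=C/CCO[Si](C)(C)C(C)(C)C | intermediate
15 | tert-butyl{2-[(1R,2S,3S)-2-{3-[(tert-butyldiphenylsilyl)oxy]propyl}-3-chloro-2-methyl-6-methylidenecyclohexyl]ethoxy}dimethylsilane (ring A: C3 chlorine equatorial, C4 methyl axial, H-5 axial) | CC(C)(C)[Si](c1ccccc1)(c1ccccc1)OCCC[C@]2(C)[C@@H](Cl)CCC(=C)[C@H]2CCO[Si](C)(C)C(C)(C)C | intermediate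
16 | 2-[(1R,2S,3S)-2-{3-[(tert-butyldiphenylsilyl)oxy]propyl}-3-chloro-2-methyl-6-methylidenecyclohexyl]ethan-1-ol | CC(C)(C)[Si](c1ccccc1)(c1ccccc1)OCCC[C@]2(C)[C@@H](Cl)CCC(=C)[C@H]2CCO | intermediate
17 | 2-[(1R,2S,3S)-2-{3-[(tert-butyldiphenylsilyl)oxy]propyl}-3-chloro-2-methyl-6-methylidenecyclohexyl]acetaldehyde | CC(C)(C)[Si](c1ccccc1)(c1ccccc1)OCCC[C@]2(C)[C@@H](Cl)CCC(=C)[C@H]2CC=O | intermediate
18 | 3,3-dimethoxyprop-1-yne | C#CC(OC)OC | starting material
19 | (3,3-dimethoxyprop-1-yn-1-yl)lithium | [Li]C#CC(OC)OC | intermediate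
20 | methyl 4,4-dimethoxybut-2-ynoate | COC(=O)C#CC(OC)OC | intermediate
21 | methyl (2E)-2-(diisobutylalumanyl)-4,4-dimethoxybut-2-enoate | COC(=O)/C([Al](CC(C)C)CC(C)C)=C\C(OC)OC | intermediate
22 | diisobutylaluminium alkoxide of methyl (2Z)-2-{2-[(1R,2S,3S)-2-{3-[(tert-butyldiphenylsilyl)oxy]propyl}-3-chloro-2-methyl-6-methylidenecyclohexyl]-1-hydroxyethyl}-4,4-dimethoxybut-2-enoate, both carbinol epimers | CC(C)(C)[Si](c1ccccc1)(c1ccccc1)OCCC[C@]2(C)[C@@H](Cl)CCC(=C)[C@H]2CC(O[Al](CC(C)C)CC(C)C)/C(C(=O)OC)=C/C(OC)OC | intermediate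
23 | methyl (2Z)-2-{1-acetoxy-2-[(1R,2S,3S)-2-{3-[(tert-butyldiphenylsilyl)oxy]propyl}-3-chloro-2-methyl-6-methylidenecyclohexyl]ethyl}-4,4-dimethoxybut-2-enoate, both epimers at the acetoxy carbon | CC(C)(C)[Si](c1ccccc1)(c1ccccc1)OCCC[C@]2(C)[C@@H](Cl)CCC(=C)[C@H]2CC(OC(C)=O)/C(C(=O)OC)=C/C(OC)OC | intermediate
24 | methyl (2Z)-2-{1-acetoxy-2-[(1R,2S,3S,5S)-2-{3-[(tert-butyldiphenylsilyl)oxy]propyl}-3-chloro-5-hydroxy-2-methyl-6-methylidenecyclohexyl]ethyl}-4,4-dimethoxybut-2-enoate, both epimers at the acetoxy carbon | CC(C)(C)[Si](c1ccccc1)(c1ccccc1)OCCC[C@]2(C)[C@@H](Cl)C[C@H](O)C(=C)[C@H]2CC(OC(C)=O)/C(C(=O)OC)=C/C(OC)OC | intermediate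
25 | methyl (1S,3S,4S,5R,9R,10S)-4-{3-[(tert-butyldiphenylsilyl)oxy]propyl}-3-chloro-9-(dimethoxymethyl)-1-hydroxy-4,10-dimethyl-1,2,3,4,5,6,9,10-octahydronaphthalene-8-carboxylate (overview numbering; trans-fused) | CC(C)(C)[Si](c1ccccc1)(c1ccccc1)OCCC[C@]2(C)[C@@H](Cl)C[C@H](O)[C@]3(C)[C@@H](C(OC)OC)C(C(=O)OC)=CC[C@@H]23 | intermediate
26 | methyl (1S,3S,4S,5R,9R,10S)-3-chloro-9-(dimethoxymethyl)-1-hydroxy-4-(3-hydroxypropyl)-4,10-dimethyl-octahydronaphthalene-8-carboxylate | OCCC[C@]2(C)[C@@H](Cl)C[C@H](O)[C@]3(C)[C@@H](C(OC)OC)C(C(=O)OC)=CC[C@@H]23 | intermediate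
27 | methyl (1S,3S,4S,5R,9R,10S)-3-chloro-9-(dimethoxymethyl)-1-hydroxy-4,10-dimethyl-4-(3-oxopropyl)-octahydronaphthalene-8-carboxylate | O=CCC[C@]2(C)[C@@H](Cl)C[C@H](O)[C@]3(C)[C@@H](C(OC)OC)C(C(=O)OC)=CC[C@@H]23 | intermediate
28 | methyl (1S,3S,4S,5R,9R,10S)-3-chloro-9-(dimethoxymethyl)-1-hydroxy-4-[(3R)-3-hydroxy-4-methylpent-4-en-1-yl]-4,10-dimethyl-octahydronaphthalene-8-carboxylate | C=C(C)[C@H](O)CC[C@]2(C)[C@@H](Cl)C[C@H](O)[C@]3(C)[C@@H](C(OC)OC)C(C(=O)OC)=CC[C@@H]23 | intermediate
29 | CNP0159496.2, methyl (1S,3S,4S,5R,9R,10S)-3-chloro-9-formyl-1-hydroxy-4-[(3R)-3-hydroxy-4-methylpent-4-en-1-yl]-4,10-dimethyl-octahydronaphthalene-8-carboxylate | C=C(C)[C@H](O)CC[C@]1(C)[C@@H](Cl)C[C@H](O)[C@]2(C)[C@@H](C=O)C(C(=O)OC)=CC[C@@H]12 | target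

**Step count and risks**

Total step count: 19. Longest linear sequence: 18 steps (steps 1–11 and 13–19); step 12 is a one-step side branch.

Steps most likely to fail:

1. Step 15 (key step, proposed new method). The C10 radical may be reduced (net hydrogenation of the methylidene), or the allylic alcohol may isomerise, before the hindered 6-endo addition to the β-substituted acrylate takes place. The fallback sets out from 24 and uses known chemistry. Mukaiyama hydration (Co(acac)2, PhSiH3, O2) of the methylidene should give the 1,10-diol F1. Thiocarbonyldiimidazole then closes the cis-diol to the cyclic thionocarbonate F2. Bu3SnH/AIBN should fragment it toward the tertiary C10 radical (Barton–McCombie type); 6-endo Giese cyclisation and hydrogen transfer from tin give, after work-up, the saturated 7-acetoxy ester F3. DBU (E1cB loss of acetic acid) then comes back to the route at 25.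

2. Step 9 (proposed new method). Ionisation may occur without chlorine participation (open tertiary cation and loss of the C4 configuration), or end in elimination or protodesilylation instead of ring closure. The fallback sets out from 7, uses known chemistry and installs chlorine after ring closure. Steps 5–7 run with the (2S,5S) amine should give the (2R)-chloro aldehyde F4, the alcohol F5 and the (3R)-chloro ketone F6. Grignard reagent 12 with aqueous work-up gives the antipodal chlorohydrin F7, and K2CO3/MeOH closes it with inversion at C3 to the epoxide F8. The well-known Lewis-acid epoxide–allylsilane cyclisation (Et2AlCl, CH2Cl2, −78 °C) should give the 3β-alcohol F9 with the C4 and C5 configuration of 15. Stereoretentive chlorination (SOCl2, then catalytic TiCl4 on the chlorosulfite) comes back to the route at 15.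

3. Step 18. Facial selectivity in the chromium-mediated addition may be poor, since only the external ligand distinguishes the aldehyde faces. The fallback sets out from 27: isopropenylmagnesium bromide (THF, −78 °C) should give the carbinol epimer mixture F10, MnO2 oxidises the allylic alcohol to the isopropenyl ketone F11, and Corey–Bakshi–Shibata reduction (oxazaborolidine, catecholborane) comes back to the route at 28.

**Further compounds**

F1 | step 15 | tertiary C10 alcohol from Markovnikov hydration of the methylidene of 24 (1,10-diol, C10 epimers, other centres as in 24) | CC(C)(C)[Si](c1ccccc1)(c1ccccc1)OCCC[C@]2(C)[C@@H](Cl)C[C@H](O)C(C)(O)[C@H]2CC(OC(C)=O)/C(C(=O)OC)=C/C(OC)OC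
F2 | step 15 | cyclic thionocarbonate of the C1/C10 diol F1 | CC(C)(C)[Si](c1ccccc1)(c1ccccc1)OCCC[C@]2(C)[C@@H](Cl)C[C@H](OC(=S)O3)C3(C)[C@H]2CC(OC(C)=O)/C(C(=O)OC)=C/C(OC)OC
F3 | step 15 | 7-acetoxy-7,8-dihydro analogue of 25 (C7 and C8 epimers) | CC(C)(C)[Si](c1ccccc1)(c1ccccc1)OCCC[C@]2(C)[C@@H](Cl)C[C@H](O)[C@]3(C)[C@@H](C(OC)OC)C(C(=O)OC)C(OC(C)=O)C[C@@H]23
F4 | step 9 | (2R,5Z)-8-[(tert-butyldimethylsilyl)oxy]-2-chloro-5-[(trimethylsilyl)methyl]oct-5-enal (enantiomer of 8) | O=C[C@H](Cl)CC/C(C[Si](C)(C)C)=C/CCO[Si](C)(C)C(C)(C)C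
F5 | step 9 | (3R,6Z)-9-[(tert-butyldimethylsilyl)oxy]-3-chloro-6-[(trimethylsilyl)methyl]non-6-en-2-ol, both C2 epimers | CC(O)[C@H](Cl)CC/C(C[Si](C)(C)C)=C/CCO[Si](C)(C)C(C)(C)C
F6 | step 9 | (3R,6Z)-9-[(tert-butyldimethylsilyl)oxy]-3-chloro-6-[(trimethylsilyl)methyl]non-6-en-2-one (enantiomer of 10) | CC(=O)[C@H](Cl)CC/C(C[Si](C)(C)C)=C/CCO[Si](C)(C)C(C)(C)C
F7 | step 9 | (4S,5R,8Z)-11-[(tert-butyldimethylsilyl)oxy]-1-[(tert-butyldiphenylsilyl)oxy]-5-chloro-4-methyl-8-[(trimethylsilyl)methyl]undec-8-en-4-ol | CC(C)(C)[Si](c1ccccc1)(c1ccccc1)OCCC[C@@](O)(C)[C@H](Cl)CC/C(C[Si](C)(C)C)=C/CCO[Si](C)(C)C(C)(C)C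
F8 | step 9 | (S,S)-configured trisubstituted epoxide from F7 (oxygen bridging the former C–Cl and C–OH carbons, chain and allylsilane as in F7) | CC(C)(C)[Si](c1ccccc1)(c1ccccc1)OCCC[C@]2(C)O[C@H]2CC/C(C[Si](C)(C)C)=C/CCO[Si](C)(C)C(C)(C)C
F9 | step 9 | 3β-hydroxy analogue of 15 (OH in place of Cl, other centres as in 15) | CC(C)(C)[Si](c1ccccc1)(c1ccccc1)OCCC[C@]2(C)[C@@H](O)CCC(=C)[C@H]2CCO[Si](C)(C)C(C)(C)C
F10 | step 18 | side-chain carbinol epimer mixture of 28 | C=C(C)C(O)CC[C@]2(C)[C@@H](Cl)C[C@H](O)[C@]3(C)[C@@H](C(OC)OC)C(C(=O)OC)=CC[C@@H]23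
F11 | step 18 | isopropenyl ketone corresponding to 28 (side chain CH2CH2C(=O)C(CH3)=CH2) | C=C(C)C(=O)CC[C@]2(C)[C@@H](Cl)C[C@H](O)[C@]3(C)[C@@H](C(OC)OC)C(C(=O)OC)=CC[C@@H]23
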